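In a slow flask I count how many of its own relaxation times fit into the wait, which tells me how much of its beginning still shows. In these flasks starting material and partner reversibly form target and isomer of the product, target binds partner as idle adduct, and protic impurity quenches starting material. The flask asked about is Tuesday's run, followed on.

the same everywhere: starting material 0.25 M; temperature 90 °C
- Tuesday's: partner 1.3 equiv; protic impurity 0.075 M; the very flask that is asked about, followed so far
- Sunday's: partner 1.3 equiv; protic impurity 0.050 M; run made earlier
- flask: partner 1.30 equiv; protic impurity 0.0750 M; time 3.0 h

| run | time / h | target / % |
|---|---|---|
| Tuesday's | 0.500 | 30.5 |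
| Tuesday's | 1.00 | 25.9 |
| Tuesday's | 1.33 | 25.2 |
| Tuesday's | 2.00 | 24.2 |
| Tuesday's | 2.50 | 23.7 |
| Sunday's | 0.250 | 34.3 |
| Sunday's | 0.417 | 31.2 |
| Sunday's | 0.833 | 27.7 |
| Sunday's | 1.50 | 24.4 |
| Sunday's | 3.00 | 23.3 |

(each reading ± 0.5 percentage points)

- violet: at 3.0 h add partner, 100% of the amount charged, then wait 1.5 h
- blue: at 3.0 h add starting material, 50.0% of the amount charged, then wait 1.5 h
- amber: change nothing and wait 1.5 h more
- ochre: at 3.0 h raise the temperature by 10 K, then wait 1.5 h

- for target the idle adduct is counted in
- the volume of additions can be left aside
- reactions considered so far: partner + target <-> idle adduct; starting material + partner <-> target; starting material + protic impurity -> quenched substrate; starting material + partner <-> isomer of the product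
- the earlier runs do not show what temperature does; that part of a forecast is a guess

- target, in percent of the starting material first charged, at 3.0 h
- which option adds most target ("none" when 2 percentage points or less is all one gets) (violet / blue / amber / ochre / none)
- target present, in percent of the starting material first charged, after blue
- target present, in percent of the starting material first charged, after ochre

In Sunday's run target falls from 31.2% at 0.417 h to 24.4% at 1.50 h, and its last reading is 23.3%. I take the excess over that last reading as decaying exponentially, which gives a relaxation time τ = 0.549 h, a rough reading given the scatter. The number I carry is N = t/τ, the relaxation times elapsed at time t. For Tuesday's flask at 3.0 h, N = 5.46, so on this reckoning about 0.425% of the early excess remains, and I read that flask as near thermodynamic control, not kinetic.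

To test τ on the other run, I start from Tuesday's 30.5% at 0.500 h, take Tuesday's last reading as the level, and predict 26.4% at 1.00 h, against the reading 25.9%. The gap is about the scatter.

But N says how far the early relaxation has gone, not at what level it ends. For the level I take Tuesday's last reading, 23.7%, and I expect amber to gain no more than 2 percentage points. At balance, free target over starting material goes with free partner, so I choose violet, which raises free partner, and not blue, which consumes it. Ochre stays a guess.

The forecast gives 23%, blue, 37% after blue and 22% after ochre, holding that “Fresh starting material, however, creates new product”.

The flask gives 23.6% and violet as best: violet adds 11 points, blue 6.1 points (reaching 29.7%), amber −0.3 points, and ochre −8.5 points (reaching 15.1%).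

    partner + target ⇌ idle adduct, settled at all times (K = 1.30 /M, ΔH = −2.00 kJ/mol)
    starting material + partner ⇌ target (K = 4.30 /M, k = 0.00710 /M/s, Ea = 62.0 kJ/mol, ΔH = −48.0 kJ/mol)
    starting material + protic impurity → quenched substrate (k = 1.70 × 10⁻⁴ /M/s, Ea = 73.0 kJ/mol)
    starting material + partner ⇌ isomer of the product (K = 9.10 /M, k = 0.00330 /M/s, Ea = 68.0 kJ/mol, ΔH = 20.0 kJ/mol)
    (constants at 90 °C)

The back reaction of target to starting material + partner may be called the main reason for the low level in Tuesday's flask: the same run without it stands at 93.6%, against 23.6%. Now take the neighbour flask with 0.10 M of starting material. If τ stretched in proportion to the dilution, N there is about 2.18, which leaves about 11.3% of the excess, so I expect isomer of the product per free target to stay near the 2.12 of Tuesday's flask. After 3.00 h the neighbour holds 16.8% target, idle adduct counted in, and 32.3% isomer of the product, which is 2.13 per free target.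

The runs were generated by integration with constants of no real substance; the scatter is artificial.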